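Our vessel is closed, so whatever is charged as D stays in it in some form, and the question is how that charge ends up shared.

| flask | D | J | remark | time |
|---|---|---|---|---|
| Saturday's | 1.3 M | 0.040 M | run made earlier |  |
| maple | 2.0 M | 0.0400 M |  | 15 h |
| alder | 2.0 M | 0.0520 M |  | 15 h |
| birch | 2.0 M | 0.0680 M |  | 15 h |

Saturday's run (percent of the D charged)

| time / h | X / % | L / % | G / % | D / % | Z / % |
|---|---|---|---|---|---|
| 0.667 | 4 | 1 | 0 | 81 | 18 |
| 1.33 | 4 | 4 | 0 | 65 | 32 |
| 2.00 | 4 | 9 | 0 | 53 | 38 |
| 3.00 | 5 | 10 | 1 | 36 | 45 |
| 5.00 | 11 | 24 | 6 | 20 | 44 |
| 10.0 | 15 | 33 | 3 | 5 | 44 |

(scatter of a reading: 2 percentage points)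

- no earlier run changes the charge of J; that part of a forecast is a guess

- which of these there is most of at the end, counted by the D in it, maple (Z / G / X / L)
- which of these there is most of at the end, counted by the D in it, alder (Z / G / X / L)
- which of these there is most of at the end, counted by the D in it, birch (Z / G / X / L)
- amount of the one of these that there is most of at the end, in percent of the D charged, maple
- amount of the one of these that there is most of at the end, in percent of the D charged, alder
- amount of the one of these that there is most of at the end, in percent of the D charged, birch

D falls like a first-order lag, which multiplies what is left by the same factor over each equal span. Saturday's reading of 20 % at 5.00 h therefore gives us 0.800 % left at 15 h. Is it truly such a lag? Squaring that reading predicts 4.00 % at 10.0 h, and 5 % was read, so it passes, though D's larger charge in the new flasks remains untested.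

The harder question is Z, which in Saturday's run reads 44 % at 5.00 h and 44 % at 10.0 h, standing still while D still feeds it. Either whatever carries Z onward has died, or Z, X and L have reached a balance, with their steps running both ways. That second case is thermodynamic control.

We take the balance and set its zero at the case without preference, a third for each form. The pool share of Z, its part of Z + X + L once these stop moving, reads 47.8 % in Saturday's run at 10.0 h, more than that zero.

One objection is that each reading carries 2 percentage points and D at 10.0 h is still entering, so this share may lean high. Another is that J was never varied. We let J act through G, which Saturday's run reads at 3 % at 10.0 h. Taking out that G and the D left, our own reckoning for maple is Z at 46.0 %. Alder and birch should differ from maple by their change in G, with Z ahead of L, as it reads in Saturday's run at 10.0 h.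

The forecast differs. It gives Z at 60 % in maple, Z at 50 % in alder and L at 41 % in birch, reading the stall as “J driving Z onward, with J used up after limited turnover”.

The flask puts Z first at 42.3 % in maple, 42.0 % in alder and 41.7 % in birch, where L reaches 35.3 %, less than Z.

    D → Z (k = 8.70 × 10⁻⁵ s⁻¹)
    Z ⇌ X (K = 0.460, k = 1.00 × 10⁻⁴ s⁻¹)
    Z + J → G (k = 1.00 × 10⁻⁴ L mol⁻¹ s⁻¹)
    X ⇌ L (K = 1.90, k = 6.20 × 10⁻⁴ s⁻¹)

Our reckoning of Z stands 3.7 points high for maple, on the side we allowed for. Part of what keeps Z ahead in birch is the two returns acting together, X to Z and L to X. In birch, Z ends at 2.97 % without the first and 6.19 % without the second, against 41.7 % with both.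

Now read maple at 40 h. The pool share, on the charge less maple's G, gives 46.9 %, and the computed Z is 42.0 %, against 42.3 % at 15 h.

The runs are simulated from invented constants.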